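All runs are simulated for substances that don't exist; the scatter is artificial.

**The amounts.** The spring run held 0.200 M of starting material against 0.0200 M of free catalyst, a catalyst share of 10.0% of the charge. I followed it as the fraction of that charge turned into product.

| flask | starting material | free catalyst | time |
|---|---|---|---|
| spring | 0.200 M | 0.0200 M |  |
| dusk | 0.600 M | 0.0200 M |  |
| noon | 0.200 M | 0.0300 M |  |
| midnight | 0.200 M | 0.0200 M | 260 min |

| run | time / min | [product] / M |
|---|---|---|
| spring run | 3.5 | 0.0021 |
| spring run | 7.9 | 0.0065 |
| spring run | 18 | 0.0194 |
| spring run | 39 | 0.0444 |
| spring run | 88 | 0.0938 |
| dusk run | 3.5 | 0.0065 |
| dusk run | 7.9 | 0.0180 |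
| dusk run | 18 | 0.0547 |
| dusk run | 39 | 0.1280 |
| dusk run | 88 | 0.2461 |
| noon run | 3.5 | 0.0019 |
| noon run | 7.9 | 0.0078 |
| noon run | 18 | 0.0250 |
| noon run | 39 | 0.0540 |
| noon run | 88 | 0.1075 |

(readings scatter by 0.001 M)

- Overall: starting material -> product, with free catalyst as catalyst.
- Constant volume, constant temperature.
- A reading of a species includes what of it is bound.
- An order is taken over about fifteen percent of the charge, up and down.

- the exponent of [starting material] in the starting rate at the charge of the spring run (at the point where two percent of the starting material have become product) (one fixed amount of product, the same in the runs compared)
- the exponent of [free catalyst] in the starting rate at the charge of the spring run (at the point where two percent of the starting material have become product)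
- product in the midnight run at 260 min, as a share of the starting material charged

**First minutes.** By the first reading of the spring run 1.05% had turned, at a rough 0.00300 /min of the charge, and between the second and third readings the rate read 0.00639 /min, faster. The second reading stood at 3.25%, so the point asked for the orders, two percent turned, lay between the first two readings of the spring run.

**The middle.** From 18 min to 39 min the spring run read 0.00595 /min, no faster, with the unturned fraction down to 77.8% at the end of that stretch.

**The end.** The last two spring readings gave 128 min for my clock, the time in which the unturned fraction falls by a factor e between the last two readings, a pseudo-first-order time constant. The midnight run repeats the spring charge, so I ran the clock on from 46.9% at 88 min to 260 min and got 86.1%. The dusk run read a longer clock, 170 min, a warning against my number.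

**The forecast.** It gave an order of 0.75 (0.55 to 1) in starting material, 0.6 (0.35 to 0.85) in free catalyst and 82% (73% to 90%) for the midnight run, extrapolating “with some slowing as seen at dusk”.

**The result.** The flask gave an order of 0.74 in starting material, 0.41 in free catalyst, below the forecast, and 82.2% for the midnight run, below my clock.

    2 active catalyst ⇌ catalyst dimer, settled at all times (517.0 /M)
    active catalyst + starting material → product + active catalyst (2.076 /M/min)
    free catalyst → active catalyst (0.1104 /min)
    active catalyst + product ⇌ catalyst-product complex, settled at all times (17.00 /M)

Taken from the spring reading at 88 min to the midnight result at 260 min, the clock averaged 157 min, longer than my 128 min. The midnight run ended 5.2 percentage points short of the same run without the complex, which reaches 87.5%, because active catalyst joins product as catalyst-product complex. In the dusk run the clock put half the charge at 116 min, and the dusk run got there later, at 120 min.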